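**Plan**

- Atoms are numbered along the target SMILES: C1 is the exocyclic CH2 on C2, O9 is the pyran oxygen, C5 and C10 are the pyran ring-fusion carbons, and C14 and C15 are the cyclobutane CH carbons. C12–C13 is a plain CH2–CH2 bridge between the quaternary ether carbon C10 of the pyran and cyclobutane C14, so a vinyl group on each of these carbons can be joined by metathesis and the alkene then saturated.
- Retrosynthetic cuts, in order: C1=C2 (methylenation of a C2 ketone), C12–C13 (hydrogenation, then ring-closing metathesis), O9–C10 (palladium allylic etherification), C6–C7 (reductive alkylation of the gem-dimethylated acylphloroglucinol trione), C4–C5 (Michael addition to a cyclobutyl vinyl ketone).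
- Forward order: the cyclobutane is made first (ring contraction of a diazocyclopentanone, then C–H alkenylation); the chain is joined at C4–C5 and then C6–C7; the pyran closes next and the nine-membered ring last.
- Stereochemistry: C14/C15 come from an alkaloid-controlled ketene amidation, a directed cis C–H alkenylation and epimerisation to trans. C5 comes from enamine catalysis with a diarylprolinol ether. C10 comes from the Trost ligand acting on an equilibrating π-allyl complex.

Key step: step 18

Assumption: (+)-cinchonine is taken to give the (S)-configured cyclobutane amide; if the sense of induction is the reverse, cinchonidine takes its place and nothing else changes. The Trost ligand enantiomer that gives the (R)-configured ether carbon C10 is chosen by trial.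

**Route**

Step 1
Reactants: 1 2,2-dimethylcyclopentan-1-one
Product: 3 5-diazo-2,2-dimethylcyclopentan-1-one, via trifluoroacetyl ketone 2 (not isolated)
Conditions: LiN(SiMe3)2, THF, −78 °C, then CF3CO2CH2CF3; aq. HCl work-up; crude 2, 4-acetamidobenzenesulfonyl azide, Et3N, H2O, MeCN, rt
Reagents that add atoms: 2,2,2-trifluoroethyl trifluoroacetate, O=C(OCC(F)(F)F)C(F)(F)F (its CF3CO group stays only in 2); 4-acetamidobenzenesulfonyl azide, CC(=O)Nc1ccc(cc1)S(=O)(=O)N=[N+]=[N-]
Why: Detrifluoroacetylative diazo transfer: the enolate can form only at C5, its trifluoroacetyl derivative takes the diazo group from the sulfonyl azide and loses the activating acyl group as the N-acyl sulfonamide.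

Step 2
Reactants: 3 5-diazo-2,2-dimethylcyclopentan-1-one
Product: 5 (S)-2,2-dimethyl-N-(quinolin-8-yl)cyclobutane-1-carboxamide, via ketene 4 (not isolated)
Conditions: hν (254 nm), quinolin-8-amine (3 equiv), (+)-cinchonine (10 mol %), THF, rt; recrystallisation
Reagents that add atoms: quinolin-8-amine, Nc1cccc2cccnc12
Why: Photochemical Wolff rearrangement contracts the ring to the cyclobutylidene ketene, and in the catalytic asymmetric ketene amidation the cinchona alkaloid controls the face on which the amine adduct is protonated, which sets the carboxamide-bearing stereocentre; crystallisation should raise the enantiomeric purity.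

Step 3
Reactants: 5 (S)-2,2-dimethyl-N-(quinolin-8-yl)cyclobutane-1-carboxamide
Product: 6 (1S,4R)-2,2-dimethyl-4-(2-methylprop-1-en-1-yl)-N-(quinolin-8-yl)cyclobutane-1-carboxamide (cis)
Conditions: Pd(OAc)2 (15 mol %), Ag2CO3 (1 equiv), 1-iodo-2-methylprop-1-ene (2 equiv), t-BuOMe, 90 °C, sealed tube
Reagents that add atoms: 1-iodo-2-methylprop-1-ene, CC(C)=CI
Why: Aminoquinoline-directed palladium-catalysed C(sp3)–H alkenylation: the five-membered palladacycle can form only at the C4 methylene on the face of the amide, so the alkenyl group enters cis and the configuration of C4 follows from that of C1.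

Step 4
Reactants: 6 (1S,4R)-2,2-dimethyl-4-(2-methylprop-1-en-1-yl)-N-(quinolin-8-yl)cyclobutane-1-carboxamide
Product: 8 (1R,4R)-2,2-dimethyl-4-(2-methylprop-1-en-1-yl)cyclobutane-1-carbaldehyde, via cis-aldehyde 7 (not isolated)
Conditions: Cp2Zr(H)Cl (2.5 equiv), THF, rt; aqueous work-up; then KOH, MeOH, rt
Reagents that add atoms: none
Why: Schwartz reduction of the amide stops at the aldehyde after hydrolysis, and base then epimerises the aldehyde α-carbon to the more stable trans-1,2-disubstituted cyclobutane, which inverts C1 and leaves C4 as set in step 3.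

Step 5
Reactants: 8 (1R,4R)-2,2-dimethyl-4-(2-methylprop-1-en-1-yl)cyclobutane-1-carbaldehyde
Product: 9 (2R,3R)-2-ethenyl-1,1-dimethyl-3-(2-methylprop-1-en-1-yl)cyclobutane
Conditions: Ph3PCH3Br, KOtBu, THF, 0 °C to rt
Reagents that add atoms: methyltriphenylphosphonium bromide, [Br-].C[P+](c1ccccc1)(c1ccccc1)c1ccccc1
Why: Wittig methylenation of an aldehyde; the trans aldehyde is already the stable epimer, so the basic ylide should not erode it.

Step 6
Reactants: 9 (2R,3R)-2-ethenyl-1,1-dimethyl-3-(2-methylprop-1-en-1-yl)cyclobutane
Product: 11 (1S,2R)-2-ethenyl-3,3-dimethylcyclobutane-1-carbaldehyde, via epoxide 10 (not isolated)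
Conditions: mCPBA (1.0 equiv), CH2Cl2, 0 °C; then H5IO6, THF–H2O, 0 °C to rt
Reagents that add atoms: 3-chloroperbenzoic acid, OOC(=O)c1cccc(Cl)c1
Why: Prilezhaev epoxidation picks the trisubstituted alkene over the vinyl group because it is far more nucleophilic, and periodic acid then opens and cleaves the epoxide to the aldehyde and acetone.

Step 7
Reactants: 11 (1S,2R)-2-ethenyl-3,3-dimethylcyclobutane-1-carbaldehyde
Product: 12 1-[(1S,2R)-2-ethenyl-3,3-dimethylcyclobutyl]prop-2-en-1-ol (both carbinol epimers)
Conditions: CH2=CHMgBr, THF, −78 °C; H2O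
Reagents that add atoms: vinylmagnesium bromide, C=C[Mg]Br
Why: Grignard 1,2-addition to the aldehyde; the new carbinol centre needs no control because it is oxidised in the next step.

Step 8
Reactants: 12 1-[(1S,2R)-2-ethenyl-3,3-dimethylcyclobutyl]prop-2-en-1-ol
Product: 13 1-[(1S,2R)-2-ethenyl-3,3-dimethylcyclobutyl]prop-2-en-1-one
Conditions: Dess–Martin periodinane, CH2Cl2, 0 °C; used at once
Reagents that add atoms: none
Why: Dess–Martin oxidation gives the vinyl ketone under neutral conditions, and the ring carbon next to the ketone stays trans because that is its stable configuration.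

Step 9
Reactants: 14 ethyl acetate; 15 but-3-en-2-one
Product: 16 ethyl 3-hydroxy-3-methylpent-4-enoate (racemic)
Conditions: LiN(iPr)2, THF, −78 °C, 14; then 15; AcOH quench
Reagents that add atoms: none
Why: Kinetic aldol-type 1,2-addition of the lithium ester enolate to the enone carbonyl at low temperature; the tertiary carbinol is left racemic on purpose because step 17 passes through a π-allyl complex that erases it.

Step 10
Reactants: 16 ethyl 3-hydroxy-3-methylpent-4-enoate
Product: 17 ethyl 3-methyl-3-(triethylsilyloxy)pent-4-enoate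
Conditions: Et3SiOTf, 2,6-lutidine, CH2Cl2, 0 °C
Reagents that add atoms: triethylsilyl trifluoromethanesulfonate, CC[Si](CC)(CC)OS(=O)(=O)C(F)(F)F
Why: Silylation of a hindered tertiary alcohol with a silyl triflate; the ether blocks retro-aldol cleavage in the following steps.

Step 11
Reactants: 17 ethyl 3-methyl-3-(triethylsilyloxy)pent-4-enoate
Product: 18 3-methyl-3-(triethylsilyloxy)pent-4-enal
Conditions: iBu2AlH (1.1 equiv), CH2Cl2, −78 °C; Rochelle salt work-up
Reagents that add atoms: none
Why: Partial ester reduction with iBu2AlH: the tetrahedral aluminium hemiacetal is stable at −78 °C and releases the aldehyde only on work-up.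

Step 12
Reactants: 19 phloroglucinol; 20 isobutyryl chloride
Product: 21 2-methyl-1-(2,4,6-trihydroxyphenyl)propan-1-one
Conditions: AlCl3, PhNO2–CS2, 50 °C
Reagents that add atoms: none
Why: Friedel–Crafts C-acylation of the electron-rich arene; the first acyl group deactivates the ring against a second one.

Step 13
Reactants: 21 2-methyl-1-(2,4,6-trihydroxyphenyl)propan-1-one
Product: 22 3,5-dihydroxy-6,6-dimethyl-2-(2-methylpropanoyl)cyclohexa-2,4-dien-1-one (isobutyrylfilicinic acid)
Conditions: NaOMe, MeI (2.1 equiv), MeOH, 0 °C to rt; aq. HCl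
Reagents that add atoms: iodomethane, CI
Why: Alkylative dearomatisation: the phenolate is C-methylated twice at the same ring carbon, which gives the gem-dimethyl enolised trione and leaves one ring CH (C4) as the only nucleophilic carbon.

Step 14
Reactants: 18 3-methyl-3-(triethylsilyloxy)pent-4-enal; 13 1-[(1S,2R)-2-ethenyl-3,3-dimethylcyclobutyl]prop-2-en-1-one
Product: 23 (2R,3RS)-2-{3-[(1S,2R)-2-ethenyl-3,3-dimethylcyclobutyl]-3-oxopropyl}-3-methyl-3-(triethylsilyloxy)pent-4-enal
Conditions: (R)-2-[methoxy(diphenyl)methyl]pyrrolidine (10 mol %), ethyl 3,4-dihydroxybenzoate (20 mol %), CHCl3, 4 °C to rt; 18 in excess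
Reagents that add atoms: none
Why: Enamine-catalysed Michael addition of an aldehyde to a vinyl ketone: the diarylmethyl ether group of the (R)-catalyst shields one face of the E-enamine of 18, so the enone terminus is delivered to the other face and C5 (the aldehyde α-carbon) is set as R by the catalyst, while the racemic silyloxy carbon next to it is carried as two epimers.

Step 15
Reactants: 23 (keto aldehyde); 22 isobutyrylfilicinic acid
Product: 25 4-[(2S,3RS)-2-{3-[(1S,2R)-2-ethenyl-3,3-dimethylcyclobutyl]-3-oxopropyl}-3-methyl-3-(triethylsilyloxy)pent-4-en-1-yl]-3,5-dihydroxy-6,6-dimethyl-2-(2-methylpropanoyl)cyclohexa-2,4-dien-1-one, via alkylidene trione 24 (not isolated)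
Conditions: diethyl 2,6-dimethyl-1,4-dihydropyridine-3,5-dicarboxylate (1.1 equiv), L-proline (10 mol %), CH2Cl2, rt
Reagents that add atoms: none
Why: Three-component reductive alkylation: Knoevenagel condensation of the aldehyde with the single ring CH of 22 gives the alkylidene trione, which the Hantzsch ester reduces at once by conjugate hydride transfer, so neither a second trione nor the ketone of the arm should intervene and C5 is not touched.

Step 16
Reactants: 25 (silyl ether)
Product: 26 4-[(2S,3RS)-2-{3-[(1S,2R)-2-ethenyl-3,3-dimethylcyclobutyl]-3-oxopropyl}-3-hydroxy-3-methylpent-4-en-1-yl]-3,5-dihydroxy-6,6-dimethyl-2-(2-methylpropanoyl)cyclohexa-2,4-dien-1-one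
Conditions: HF·pyridine, pyridine, THF, 0 °C
Reagents that add atoms: none
Why: Fluoride-driven cleavage of the triethylsilyl ether under buffered conditions, mild enough that the tertiary allylic alcohol should not ionise before the palladium step.

Step 17
Reactants: 26 (tertiary allylic alcohol)
Product: 27 (2R,3S)-2-ethenyl-3-{3-[(1S,2R)-2-ethenyl-3,3-dimethylcyclobutyl]-3-oxopropyl}-5-hydroxy-2,8,8-trimethyl-6-(2-methylpropanoyl)-3,4-dihydro-2H-chromen-7(8H)-one (2-vinyl trans to the 3-alkyl arm)
Conditions: Pd2(dba)3·CHCl3 (2.5 mol %), N,N′-(trans-cyclohexane-1,2-diyl)bis[2-(diphenylphosphanyl)benzamide] (7.5 mol %, the enantiomer that sets C10 as R), CH2Cl2, 4 Å molecular sieves, rt; stopped at full conversion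
Reagents that add atoms: none
Why: Tsuji–Trost allylic etherification run as a Trost asymmetric cyclisation: the enolised trione (a vinylogous acid) activates the tertiary allylic alcohol for ionisation by zerovalent palladium, the π-allyl complex equilibrates through its unsubstituted terminus so both carbinol epimers converge, and the free enol oxygen next to the gem-dimethyl carbon (the other is held in the hydrogen bond to the acyl group) closes the six-membered ring at the substituted terminus under control of the ligand, which sets C10.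

Step 18
Reactants: 27 (divinyl seco ketone)
Product: 28 tetracyclic cis-cyclononenone (the target skeleton with C2=O and a Z C12=C13 double bond)
Conditions: RuCl2(H2IMes)(=CH–C6H4-2-OiPr) (second-generation Hoveyda–Grubbs catalyst, 2 × 10 mol %), toluene (0.5 mM), 60 °C, argon sparge
Reagents that add atoms: none
Why: Ring-closing alkene metathesis: the ruthenium alkylidene should load on the less hindered vinyl group at C14, add to the vinyl group at C10 to give a metallacyclobutane and collapse with loss of ethylene to the C12=C13 bond. The closest known reaction type is metathesis closure of medium-ring cycloalkenes between hindered vinyl groups, one on a gem-dimethylcyclobutane and one on a quaternary carbon. The nine-membered ring closes by joining the two terminal alkenes of the C10–C5–C4–C3–C2–C15–C14 chain, the new double bond lies inside the ring and can only be cis, and no stereocentre is formed. The selectivity needed is cyclisation over dimerisation; high dilution, removal of ethylene and the two pre-set trans relationships (C5/C10 on the pyran, C14/C15 on the cyclobutane), which turn both vinyl groups toward each other, should secure it. C2 is kept as a ketone because a methylidene there would close a six-membered ring with the C10 vinyl group instead, and the moderate temperature spares the allyl vinyl ether unit from Claisen rearrangement.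

Step 19
Reactants: 28 (cis-cyclononenone)
Product: 29 saturated tetracyclic ketone (the target skeleton with C2=O)
Conditions: H2 (4 atm), RhCl(PPh3)3 (10 mol %), benzene–EtOH, rt
Reagents that add atoms: none
Why: Homogeneous hydrogenation with RhCl(PPh3)3 should saturate only the strained cis-disubstituted C12=C13 bond; the tetrasubstituted enol double bonds and the ketones are inert, and this catalyst avoids the double-bond migration toward C14 and the allylic C–O hydrogenolysis that a heterogeneous palladium catalyst could cause.

Step 20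
Reactants: 29 (saturated ketone)
Product: 30 target CNP0497637.2
Conditions: Ph3PCH3Br (6 equiv), KOtBu (6 equiv), THF, 0 to 40 °C; aq. NH4Cl
Reagents that add atoms: methyltriphenylphosphonium bromide, [Br-].C[P+](c1ccccc1)(c1ccccc1)c1ccccc1
Why: Wittig methylenation: the first equivalent of ylide turns the enolised trione into its enolate, which shields those carbonyl groups, and the excess adds to the only free ketone at C2; C15 next to it keeps the trans ring fusion, which is the stable one in the nine-membered ring.

**Compound list**

1 | 2,2-dimethylcyclopentan-1-one | CC1(C)CCCC1=O | starting material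
2 | 2,2-dimethyl-5-(trifluoroacetyl)cyclopentan-1-one | CC1(C)CCC(C(=O)C(F)(F)F)C1=O | intermediate (not isolated)
3 | 5-diazo-2,2-dimethylcyclopentan-1-one | CC1(C)CCC(=[N+]=[N-])C1=O | intermediate
4 | (2,2-dimethylcyclobutylidene)methanone (ketene) | CC1(C)CCC1=C=O | intermediate (not isolated)
5 | (S)-2,2-dimethyl-N-(quinolin-8-yl)cyclobutane-1-carboxamide | O=C(Nc1cccc2cccnc12)[C@H]1CCC1(C)C | intermediate
6 | (1S,4R)-2,2-dimethyl-4-(2-methylprop-1-en-1-yl)-N-(quinolin-8-yl)cyclobutane-1-carboxamide (cis) | O=C(Nc1cccc2cccnc12)[C@H]1[C@@H](C=C(C)C)CC1(C)C | intermediate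
7 | (1S,4R)-2,2-dimethyl-4-(2-methylprop-1-en-1-yl)cyclobutane-1-carbaldehyde (cis) | O=C[C@H]1[C@@H](C=C(C)C)CC1(C)C | intermediate (not isolated)
8 | (1R,4R)-2,2-dimethyl-4-(2-methylprop-1-en-1-yl)cyclobutane-1-carbaldehyde (trans) | O=C[C@@H]1[C@@H](C=C(C)C)CC1(C)C | intermediate
9 | (2R,3R)-2-ethenyl-1,1-dimethyl-3-(2-methylprop-1-en-1-yl)cyclobutane | C=C[C@@H]1[C@@H](C=C(C)C)CC1(C)C | intermediate
10 | 3-[(1S,2R)-2-ethenyl-3,3-dimethylcyclobutyl]-2,2-dimethyloxirane (both oxirane epimers) | C=C[C@@H]1[C@@H](C2OC2(C)C)CC1(C)C | intermediate (not isolated)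
11 | (1S,2R)-2-ethenyl-3,3-dimethylcyclobutane-1-carbaldehyde | C=C[C@@H]1[C@@H](C=O)CC1(C)C | intermediate
12 | 1-[(1S,2R)-2-ethenyl-3,3-dimethylcyclobutyl]prop-2-en-1-ol (both carbinol epimers) | C=C[C@@H]1[C@@H](C(O)C=C)CC1(C)C | intermediate
13 | 1-[(1S,2R)-2-ethenyl-3,3-dimethylcyclobutyl]prop-2-en-1-one | C=C[C@@H]1[C@@H](C(=O)C=C)CC1(C)C | intermediate
14 | ethyl acetate | CCOC(C)=O | starting material
15 | but-3-en-2-one | CC(=O)C=C | starting material
16 | ethyl 3-hydroxy-3-methylpent-4-enoate (racemic) | CCOC(=O)CC(C)(O)C=C | intermediate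
17 | ethyl 3-methyl-3-(triethylsilyloxy)pent-4-enoate (racemic) | CCOC(=O)CC(C)(O[Si](CC)(CC)CC)C=C | intermediate
18 | 3-methyl-3-(triethylsilyloxy)pent-4-enal (racemic) | O=CCC(C)(O[Si](CC)(CC)CC)C=C | intermediate
19 | phloroglucinol | Oc1cc(O)cc(O)c1 | starting material
20 | isobutyryl chloride | CC(C)C(=O)Cl | starting material
21 | 2-methyl-1-(2,4,6-trihydroxyphenyl)propan-1-one | CC(C)C(=O)c1c(O)cc(O)cc1O | intermediate
22 | 3,5-dihydroxy-6,6-dimethyl-2-(2-methylpropanoyl)cyclohexa-2,4-dien-1-one (isobutyrylfilicinic acid) | CC(C)C(=O)C1=C(O)C=C(O)C(C)(C)C1=O | intermediate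
23 | (2R,3RS)-2-{3-[(1S,2R)-2-ethenyl-3,3-dimethylcyclobutyl]-3-oxopropyl}-3-methyl-3-(triethylsilyloxy)pent-4-enal | C=C[C@@H]1[C@@H](C(=O)CC[C@H](C(C)(O[Si](CC)(CC)CC)C=C)C=O)CC1(C)C | intermediate
24 | Knoevenagel adduct: aldehyde carbon of 23 doubly bonded to C4 of 22 (alkylidene trione, alkene geometry not defined) | C=C[C@@H]1[C@@H](C(=O)CC[C@H](C(C)(O[Si](CC)(CC)CC)C=C)C=C2C(=O)C(C)(C)C(=O)C(C(=O)C(C)C)=C2O)CC1(C)C | intermediate (not isolated)
25 | 4-[(2S,3RS)-2-{3-[(1S,2R)-2-ethenyl-3,3-dimethylcyclobutyl]-3-oxopropyl}-3-methyl-3-(triethylsilyloxy)pent-4-en-1-yl]-3,5-dihydroxy-6,6-dimethyl-2-(2-methylpropanoyl)cyclohexa-2,4-dien-1-one | C=C[C@@H]1[C@@H](C(=O)CC[C@H](C(C)(O[Si](CC)(CC)CC)C=C)CC2=C(O)C(C)(C)C(=O)C(C(=O)C(C)C)=C2O)CC1(C)C | intermediate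
26 | 4-[(2S,3RS)-2-{3-[(1S,2R)-2-ethenyl-3,3-dimethylcyclobutyl]-3-oxopropyl}-3-hydroxy-3-methylpent-4-en-1-yl]-3,5-dihydroxy-6,6-dimethyl-2-(2-methylpropanoyl)cyclohexa-2,4-dien-1-one | C=C[C@@H]1[C@@H](C(=O)CC[C@H](C(C)(O)C=C)CC2=C(O)C(C)(C)C(=O)C(C(=O)C(C)C)=C2O)CC1(C)C | intermediate
27 | (2R,3S)-2-ethenyl-3-{3-[(1S,2R)-2-ethenyl-3,3-dimethylcyclobutyl]-3-oxopropyl}-5-hydroxy-2,8,8-trimethyl-6-(2-methylpropanoyl)-3,4-dihydro-2H-chromen-7(8H)-one | O=C(CC[C@H]1CC2=C(O[C@]1(C)C=C)C(C)(C)C(=O)C(C(=O)C(C)C)=C2O)[C@H]1CC(C)(C)[C@@H]1C=C | intermediate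
28 | tetracyclic cis-cyclononenone: target skeleton with C2=O and a Z C12=C13 double bond, stereocentres as in 27 | O=C1CC[C@H]2CC3=C(O[C@]2(C)/C=C\[C@@H]2[C@@H]1CC2(C)C)C(C)(C)C(=O)C(C(=O)C(C)C)=C3O | intermediate
29 | saturated tetracyclic ketone: target skeleton with C2=O, (5S,10R,14R,15S) in the numbering of the plan | O=C1CC[C@H]2CC3=C(O[C@]2(C)CC[C@@H]2[C@@H]1CC2(C)C)C(C)(C)C(=O)C(C(=O)C(C)C)=C3O | intermediate
30 | CNP0497637.2: 2-methylidene compound, (5S,10R,14R,15S) in the numbering of the plan | C=C1CC[C@H]2CC3=C(O[C@]2(C)CC[C@@H]2[C@@H]1CC2(C)C)C(C)(C)C(=O)C(C(=O)C(C)C)=C3O | target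

**Step count**

Total: 20 steps. Longest linear sequence: 15 steps (steps 1–8, then 14–20); steps 9–11 and 12–13 are two short side branches.

**Steps most likely to fail, with fallbacks**

Step 18 (ring-closing metathesis). The alkylidene formed at C13 may add only slowly to the neopentyl-type vinyl group on C10, so that dimer and oligomer formation outrun ring closure. The acidic, chelating enol of the trione may also bind ruthenium and drain the active catalyst. The fallback runs the metathesis on a masked, non-acidic substrate. It sets out from 27: the enol OH is acetylated (Ac2O, Et3N, DMAP cat., CH2Cl2, 0 °C) to the enol acetate of 27, F1. F1 is cyclised with the same ruthenium carbene at high dilution to the enol acetate of 28, F2. The acetate is then removed with K2CO3 in MeOH at 0 °C, which returns to the route at 28.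

Step 17 (palladium allylic etherification). Ionisation of the unactivated tertiary alcohol may be slow, which would let acid-promoted closure without the ligand, C-alkylation at the trione carbon or attack through the hydrogen-bonded enol oxygen take over. The fallback uses a pre-formed leaving group. It sets out from 26, which is deprotonated three times (LiN(SiMe3)2, 3.1 equiv, THF, −78 °C) and treated with ClCO2Me (1.0 equiv); the localised tertiary alkoxide should be acylated in preference to the delocalised enolates. After an AcOH quench this gives the tertiary allylic methyl carbonate of 26, F3. Classical Trost asymmetric allylic alkylation of F3 (Pd2(dba)3·CHCl3, the same ligand in whichever enantiomeric form sets C10 as R, CH2Cl2, rt) with loss of CO2 and methanol returns to the route at 27.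

Step 14 (enamine Michael addition). Enamine formation at the α-carbon next to the quaternary silyloxy centre may be slow, silanolate may be lost from the enamine, and catalyst control may be incomplete next to the racemic neighbouring centre. The fallback replaces the catalyst by a covalently bound auxiliary (Enders hydrazone chemistry). It sets out from 18 and 13: 18 is condensed with (S)-1-amino-2-(methoxymethyl)pyrrolidine to the SAMP hydrazone of 18, F4. F4 is deprotonated (LiN(iPr)2, THF, −78 °C) and the aza-enolate is added to 13 at −100 °C in a Michael addition, then quenched with AcOH, to give the SAMP hydrazone of 23, F5. The facial preference of this aza-enolate is the same as that of the (R)-configured amine catalyst. Two-phase cleavage with aqueous oxalic acid and Et2O releases the auxiliary and returns to the route at 23.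

**Further compounds**

F1 | step 18 | enol acetate of 27 (acetate on the ring enol oxygen at C5 of the chromenone) | O=C(CC[C@H]1CC2=C(O[C@]1(C)C=C)C(C)(C)C(=O)C(C(=O)C(C)C)=C2OC(C)=O)[C@H]1CC(C)(C)[C@@H]1C=C
F2 | step 18 | enol acetate of 28 | O=C1CC[C@H]2CC3=C(O[C@]2(C)/C=C\[C@@H]2[C@@H]1CC2(C)C)C(C)(C)C(=O)C(C(=O)C(C)C)=C3OC(C)=O
F3 | step 17 | tertiary allylic methyl carbonate of 26 | C=C[C@@H]1[C@@H](C(=O)CC[C@H](C(C)(OC(=O)OC)C=C)CC2=C(O)C(C)(C)C(=O)C(C(=O)C(C)C)=C2O)CC1(C)C
F4 | step 14 | SAMP hydrazone of 18 | C=CC(C)(O[Si](CC)(CC)CC)C/C=N/N1CCC[C@H]1COC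
F5 | step 14 | SAMP hydrazone of 23 | C=C[C@@H]1[C@@H](C(=O)CC[C@H](C(C)(O[Si](CC)(CC)CC)C=C)/C=N/N2CCC[C@H]2COC)CC1(C)C
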